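**Plan**
- The target is achiral. Its only ring is a 1,4-disubstituted benzene with the acyloxyethyl chain on C1 and OH on C4, so no stereochemistry has to be set.
- Retrosynthesis: the phenol is masked as its O-SiMe3 ether and the benzene ring is cut at C2-C3 and C4-C5. C3 and C4 (with the oxygen) become the two carbons of a ketene bis-silyl acetal. C5-C6-C1-C2 become C3-C6 of a 2-pyrone carrying the side chain on its C5, and the lactone bridge is lost as CO2.
- The pyrone is cut further at the ester C-O bond (docosanoyl chloride) and at the ring C5-CH2 bond (5-bromo-2-pyrone plus a 2-benzyloxyethyl boron reagent).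
- Forward: sp3-sp2 coupling on the bromopyrone, debenzylation and acylation give the pyrone ester. The ketene acetal is made separately from trimethylsilyl acetate. Cycloaddition, CO2 loss and silanol loss build the benzene ring last, and dilute acid frees the phenol.

Key step: step 5

Remark: the bridged lactone that forms in the key step is racemic and transient; it is drawn as one enantiomer, and both enantiomers give the same arene.

**Step 1**
Reactants: 1 5-bromo-2H-pyran-2-one; 2 potassium (2-benzyloxyethyl)trifluoroborate
Product: 3 5-[2-(benzyloxy)ethyl]-2H-pyran-2-one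
Conditions: PdCl2[P(t-Bu)2(C6H4-4-NMe2)]2 (cat.), Cs2CO3, PhMe-H2O (4:1), 90 °C
Reagents that add atoms: none
Why: Suzuki-Miyaura sp3-sp2 coupling of a primary alkyltrifluoroborate, in which the pyrone C5-Br bond behaves as an electron-poor vinylic bromide towards zerovalent palladium, the bulky electron-rich phosphine favours reductive elimination over β-hydride elimination, β-alkoxyethyl trifluoroborates transmetalate without losing alkoxide, and the two-phase medium limits contact of the lactone with carbonate.

**Step 2**
Reactants: 3 5-[2-(benzyloxy)ethyl]-2H-pyran-2-one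
Product: 4 5-(2-hydroxyethyl)-2H-pyran-2-one
Conditions: BCl3, CH2Cl2, -78 to 0 °C; then H2O
Reagents that add atoms: none
Why: Lewis-acid cleavage of a benzyl ether, in which BCl3 binds the ether oxygen and chloride removes the benzyl group as benzyl chloride at low temperature, leaving the conjugated lactone intact where hydrogenolysis would saturate the pyrone double bonds.

**Step 3**
Reactants: 4 5-(2-hydroxyethyl)-2H-pyran-2-one; 5 docosanoyl chloride
Product: 6 2-(6-oxo-6H-pyran-3-yl)ethyl docosanoate
Conditions: Et3N, DMAP (cat.), CH2Cl2, 0 °C to rt
Reagents that add atoms: none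
Why: DMAP-catalysed esterification of a primary alcohol with an acid chloride (nucleophilic acyl substitution), fast at 0 °C so that the base-sensitive pyrone meets only tertiary amines and only briefly.

**Step 4**
Reactants: 7 trimethylsilyl acetate
Product: 9 1,1-bis(trimethylsilyloxy)ethene, via lithium enolate 8 (not isolated)
Conditions: LiN(i-Pr)2 (commercial solution), THF, -78 °C; Me3SiCl, -78 °C to rt; pentane, filtration, distillation
Reagents that add atoms: chlorotrimethylsilane, C[Si](C)(C)Cl
Why: Kinetic deprotonation of the silyl ester and O-silylation of the lithium enolate by the hard electrophile Me3SiCl (silyl ketene acetal formation), with O- over C-silylation favoured in THF at low temperature and a non-aqueous isolation protecting the moisture-sensitive product.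

**Step 5**
Reactants: 6 2-(6-oxo-6H-pyran-3-yl)ethyl docosanoate; 9 1,1-bis(trimethylsilyloxy)ethene
Product: 12 2-(4-trimethylsilyloxyphenyl)ethyl docosanoate, via bridged lactone 10 (not isolated), via silyloxy cyclohexadiene 11 (not isolated)
Conditions: 9 (5 equiv), PhMe, sealed tube, 130 °C; volatiles removed in vacuo
Reagents that add atoms: none
Why: Proposed new method: the pyrone diene (C3=C4-C5=C6) and the electron-rich ketene acetal should combine in an inverse-electron-demand [4+2] cycloaddition (concerted and asynchronous, or stepwise through a zwitterion formed by attack of the acetal CH2 on C6; both give the same bonds), forming C6-CH2 and C3-C(OSiMe3)2 in bridged lactone 10, which then loses CO2 by retro-[4+2] to diene 11 and Me3SiOH by 1,2-elimination to give the arene. The closest known reaction type is the cycloaddition of 3- or 5-alkoxycarbonyl-2-pyrones with 1,1-dialkoxyethenes, which gives alkoxybenzoates after loss of CO2 and alcohol; here the pyrone has no activating ester and the dienophile is a bis-silyl acetal, so a forcing temperature (or 10-12 kbar at ambient temperature) is planned. The benzene ring closes by intermolecular [4+2] ring formation through a six-membered transition state, followed by aromatisation. The two bridgehead stereocentres of 10 are transient and are erased, so no stereocontrol is needed. The selectivity required is regiochemical (oxygen para, not meta, to the side chain); it is secured by the polarisation of the pyrone, whose C6 is the electrophilic terminus of the dienyl ester and pairs with the nucleophilic CH2 of the acetal, and is reinforced sterically because the bulky C(OSiMe3)2 end bonds to the unhindered C3. The saturated ester is inert under these neutral conditions, and the by-products and excess acetal are volatile.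

**Step 6**
Reactants: 12 2-(4-trimethylsilyloxyphenyl)ethyl docosanoate
Product: 13 2-(4-hydroxyphenyl)ethyl docosanoate
Conditions: 1 M aq. HCl (cat.), THF, 0 °C to rt
Reagents that add atoms: none
Why: Acid-catalysed hydrolysis of an aryl trimethylsilyl ether (silyl ether cleavage), complete within minutes under conditions far too mild to hydrolyse the long-chain alkyl ester.

**Compound list**
1 | 5-bromo-2H-pyran-2-one | O=C1C=CC(Br)=CO1 | starting material
2 | potassium (2-benzyloxyethyl)trifluoroborate | [K+].F[B-](F)(F)CCOCc1ccccc1 | starting material
3 | 5-[2-(benzyloxy)ethyl]-2H-pyran-2-one | O=C1C=CC(CCOCc2ccccc2)=CO1 | intermediate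
4 | 5-(2-hydroxyethyl)-2H-pyran-2-one | O=C1C=CC(CCO)=CO1 | intermediate
5 | docosanoyl chloride | CCCCCCCCCCCCCCCCCCCCCC(=O)Cl | starting material
6 | 2-(6-oxo-6H-pyran-3-yl)ethyl docosanoate | CCCCCCCCCCCCCCCCCCCCCC(=O)OCCC1=COC(=O)C=C1 | intermediate
7 | trimethylsilyl acetate | CC(=O)O[Si](C)(C)C | starting material
8 | lithium 1-(trimethylsilyloxy)ethen-1-olate (lithium enolate of 7, not isolated) | [Li+].[O-]C(=C)O[Si](C)(C)C | intermediate
9 | 1,1-bis(trimethylsilyloxy)ethene | C=C(O[Si](C)(C)C)O[Si](C)(C)C | intermediate
10 | 2-[8,8-bis(trimethylsilyloxy)-3-oxo-2-oxabicyclo[2.2.2]oct-5-en-6-yl]ethyl docosanoate (racemic, one enantiomer drawn, not isolated) | CCCCCCCCCCCCCCCCCCCCCC(=O)OCCC1=C[C@@H]2C(=O)O[C@H]1CC2(O[Si](C)(C)C)O[Si](C)(C)C | intermediate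
11 | 2-[4,4-bis(trimethylsilyloxy)cyclohexa-1,5-dien-1-yl]ethyl docosanoate (not isolated) | CCCCCCCCCCCCCCCCCCCCCC(=O)OCCC1=CCC(O[Si](C)(C)C)(O[Si](C)(C)C)C=C1 | intermediate
12 | 2-(4-trimethylsilyloxyphenyl)ethyl docosanoate | CCCCCCCCCCCCCCCCCCCCCC(=O)OCCc1ccc(O[Si](C)(C)C)cc1 | intermediate
13 | 2-(4-hydroxyphenyl)ethyl docosanoate | CCCCCCCCCCCCCCCCCCCCCC(=O)OCCc1ccc(O)cc1 | target

**Step count**
Total: 6 steps. Longest linear sequence: 5 steps (steps 1, 2, 3, 5, 6); step 4 is a one-step side branch.

**Steps most likely to fail**

1. Step 5 (proposed new method).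
 - What may go wrong: without an activating ester the cycloaddition may be slow. Thermal oxygen-to-carbon silyl migration or protolysis of the ketene acetal may then outrun it, or CO2 extrusion from the bridged lactone may stall.
 - Fallback (known chemistry): the aromatic ring is bought instead of built. Setting out from 5, the acid chloride is used without base (dimethyl carbonate or CH2Cl2, rt) to esterify the aliphatic hydroxyl of purchased 4-(2-hydroxyethyl)phenol. In the absence of base the phenolic hydroxyl is far less nucleophilic and should stay free. The detour comes back to the route at 13 and makes no compound outside the list (new compound: none F0).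

2. Step 1.
 - What may go wrong: carbonate or hydroxide may open the pyrone ring at C2 or C6 faster than the slow alkyl transmetalation, and the trifluoroborate may protodeboronate.
 - Fallback: setting out from 1, a Stille coupling under neutral conditions with tributyl(vinyl)stannane (Pd(PPh3)4, PhMe, 90 °C) should give 5-ethenyl-2H-pyran-2-one F1. Anti-Markovnikov hydroboration of the vinyl group with 9-borabicyclo[3.3.1]nonane (THF, 0 °C to rt) gives 5-[2-(9-borabicyclo[3.3.1]nonan-9-yl)ethyl]-2H-pyran-2-one F2. Oxidation with NaBO3·4H2O (THF-H2O, rt), chosen to avoid alkaline peroxide, then gives the alcohol. The detour comes back to the route at 4 and bypasses steps 1 and 2.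

3. Step 4.
 - What may go wrong: C-silylation of the acetate enolate may compete with O-silylation, and the product may hydrolyse or isomerise during isolation.
 - Fallback: setting out from 6, purchased 1,1-diethoxyethene replaces the silyl acetal in the cycloaddition (PhMe, sealed tube, 130 °C); dialkyl ketene acetals are the dienophile class for which the pyrone-to-aryl-ether sequence is established. The sequence runs through 2-[8,8-diethoxy-3-oxo-2-oxabicyclo[2.2.2]oct-5-en-6-yl]ethyl docosanoate F3 and 2-(4,4-diethoxycyclohexa-1,5-dien-1-yl)ethyl docosanoate F4 to 2-(4-ethoxyphenyl)ethyl docosanoate F5. The primary alkyl aryl ether is then cleaved with BCl3 and n-Bu4NI (CH2Cl2, -78 to 0 °C), which should spare the alkyl ester. The detour comes back to the route at 13.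

**Further compounds**
F0 | step 5 | none | none
F1 | step 1 | 5-ethenyl-2H-pyran-2-one | C=CC1=COC(=O)C=C1
F2 | step 1 | 5-[2-(9-borabicyclo[3.3.1]nonan-9-yl)ethyl]-2H-pyran-2-one | O=C1C=CC(CCB2C3CCCC2CCC3)=CO1
F3 | step 4 | 2-[8,8-diethoxy-3-oxo-2-oxabicyclo[2.2.2]oct-5-en-6-yl]ethyl docosanoate (racemic, one enantiomer drawn) | CCCCCCCCCCCCCCCCCCCCCC(=O)OCCC1=C[C@@H]2C(=O)O[C@H]1CC2(OCC)OCC
F4 | step 4 | 2-(4,4-diethoxycyclohexa-1,5-dien-1-yl)ethyl docosanoate | CCCCCCCCCCCCCCCCCCCCCC(=O)OCCC1=CCC(OCC)(OCC)C=C1
F5 | step 4 | 2-(4-ethoxyphenyl)ethyl docosanoate | CCCCCCCCCCCCCCCCCCCCCC(=O)OCCc1ccc(OCC)cc1
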